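**Retrosynthetic overview**

1. The five-membered ring is closed last: the C2 ketone comes from a C2 carbinol, made by nickel-catalysed methylative cyclisation of a 5-hexynal (ethynyl on C3a, aldehyde C2 on the C1 side chain); this forms C2–C3 and sets the Z-ethylidene.
2. The ethynyl carbon C3, the oxygenated C1 and C2 come from the C=O, the O–CH and the CH2O of a butenolide cycloadduct; its lactone is a temporary ring, opened by hydride reduction and alkyne homologation with epimerisation at C3a.
3. Key disconnection: the six-membered ring by [4+2] cycloaddition of a 3-methoxy-vinylallene with a chiral-pool butenolide, forming C7–C7a and C3a–C4 and setting C7a, C3a (provisionally) and C4 from the single stereocentre C1.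
4. Enabling feature: in the six-membered ring the four contiguous non-fusion atoms C7(=CH2)–C6(O)–C5H2–C4(i-Pr) are the imprint of an alkoxy-vinylallene (central allene carbon = C7, enol-ether carbon = C6), and the fusion bond C7a–C3a with its neighbours C1(O), C2 and C3 is the C=C, γ-CH–O, CH2O and C=O of a 5-(acyloxymethyl)butenolide.
5. Ring order: lactone (temporary, from the chiral pool), then the six-membered carbocycle (step 4), then the five-membered carbocycle (step 14).

Key step: step 4

Assumption: (R)-5-(hydroxymethyl)furan-2(5H)-one is taken as purchasable (the enantiomer of the common glutamic-acid-derived butenolide; otherwise it is made from commercial (R)-5-(hydroxymethyl)dihydrofuran-2(3H)-one by selenation and elimination).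

Locants: the indane numbering of the target is used for every intermediate: C1 (CH–O-2-methylbutanoyl), C2 (C=O), C3 (C=CHCH3), C3a and C7a (ring fusion, C3a next to C3), C4 (CH-i-Pr), C5 (CH2), C6 (CH–O-enoyl), C7 (C=CH2).

**Route**

Step 1
Reactants: 1 3-methylbut-1-yne
Product: 3 (E)-1-iodo-3-methylbut-1-ene, via alkenylzirconocene chloride 2 (not isolated)
Conditions: Cp2Zr(H)Cl, CH2Cl2, 0 °C → rt; then I2, 0 °C
Reagents that add atoms: iodine, II
Why: Hydrozirconation of the terminal alkyne is syn and places zirconium on the terminal carbon, and iodinolysis of the C–Zr bond with retention should give the (E)-alkenyl iodide.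

Step 2
Reactants: 4 methoxyallene; 3 (E)-1-iodo-3-methylbut-1-ene
Product: 7 (4E)-3-methoxy-6-methylhepta-1,2,4-triene, via 1-lithio-1-methoxyallene 5 (not isolated), via (1-methoxyallenyl)zinc chloride 6 (not isolated)
Conditions: n-BuLi, THF, −78 °C; ZnCl2, −78 → 0 °C; then 3, Pd(PPh3)4 (5 mol %), rt; NaHCO3 work-up, Et3N-deactivated silica
Reagents that add atoms: none
Why: α-Lithiation of methoxyallene, transmetalation to zinc and Negishi coupling at the oxygen-bearing carbon should keep the allene and the E alkene intact, as is usual for 1-alkoxyallenyl zinc reagents.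

Step 3
Reactants: 8 (R)-5-(hydroxymethyl)furan-2(5H)-one
Product: 9 [(2R)-5-oxo-2,5-dihydrofuran-2-yl]methyl 2,2-dimethylpropanoate
Conditions: t-BuCOCl, pyridine, CH2Cl2, 0 °C
Reagents that add atoms: pivaloyl chloride, CC(C)(C)C(=O)Cl
Why: Acylation of the primary alcohol gives a bulky group that shields one face of the butenolide and is later removed by the same hydride that reduces the lactone; no stereocentre is touched.

Step 4
Reactants: 7 (4E)-3-methoxy-6-methylhepta-1,2,4-triene; 9 [(2R)-5-oxo-2,5-dihydrofuran-2-yl]methyl 2,2-dimethylpropanoate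
Product: 10 cis-fused cycloadduct lactone (lactone C=O = C3, lactone O on C1, CH2OPiv = C2; cyclohexene with C7=CH2, C6(OMe)=C5, C4-i-Pr; H-7a, H-3a and H-4 all cis; CH2OPiv anti to the C7a–C7 bond)
Conditions: 7 (2 equiv), PhMe, BHT (cat.), sealed tube, 110 °C; Et3N-deactivated silica
Reagents that add atoms: none
Why: Thermal, concerted but asynchronous [4+2] cycloaddition in which the s-cis diene made of the internal allene C=C and the (E)-alkene of 7 adds suprafacially to the butenolide C=C of 9; the closest known reaction types are the Diels–Alder reactions of oxygenated vinylallenes and of 5-substituted 2(5H)-furanones. The cyclohexene ring is closed by intermolecular cycloaddition (C7–C7a between the central allene carbon and the butenolide β-carbon leading, C3a–C4 lagging), while the lactone is carried in as a temporary cis-fused ring. C7a is set by attack on the butenolide face anti to the CH2OPiv group of the existing C1 stereocentre, C3a follows from suprafacial addition to the cis alkene, and C4 from the endo transition state (lactone carbonyl under the diene) combined with the E geometry of the isopropyl-bearing alkene, which places H-4 cis to H-3a and H-7a. The step needs regioselectivity, and both diene substituents secure it: the 2-methoxy group (para director) and the terminal isopropyl group (ortho director) put the largest HOMO coefficient on the central allene carbon, which pairs with the large LUMO coefficient at the butenolide β-carbon. The product diene (exocyclic methylidene plus ring enol ether) is locked s-trans and cannot add a second dienophile, and it already carries the C7 methylidene and the C6 carbonyl, the latter masked as its methyl enol ether.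

Step 5
Reactants: 10 cis-fused cycloadduct lactone
Product: 11 lactol diol (C3 hemiacetal, free C2–OH; mixture of anomers and lactol ring sizes; stereocentres as in 10)
Conditions: i-Bu2AlH (4 equiv), CH2Cl2, −78 °C; MeOH, aq. potassium sodium tartrate
Reagents that add atoms: none
Why: Reduction of the lactone stops at the lactol because the aluminium hemiacetal is stable at −78 °C, and the pivalate is cleaved reductively in the same operation; the enol-ether diene is inert to hydride and no stereocentre is touched.

Step 6
Reactants: 11 lactol diol
Product: 13 (1R)-1-[2-ethynyl-5-methoxy-6-methylidene-3-(propan-2-yl)cyclohex-4-en-1-yl]ethane-1,2-diol (ring substituents at C7a, C3a and C4 all trans), via trans-fused lactol 12 (not isolated)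
Conditions: K2CO3, MeOH, rt (equilibration); then dimethyl (1-diazo-2-oxopropyl)phosphonate, rt → 40 °C
Reagents that add atoms: dimethyl (1-diazo-2-oxopropyl)phosphonate, COP(=O)(OC)C(=[N+]=[N-])C(C)=O
Why: In basic methanol the lactols equilibrate through the open hydroxy aldehyde, whose enolisation should epimerise C3a towards the trans-fused, decalin-like six-membered lactol (C2–O closing on C3, both fusion bonds equatorial), and Ohira–Bestmann (Seyferth–Gilbert) homologation of the open aldehyde should then give the terminal alkyne with H-3a trans to H-7a and H-4.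

Step 7
Reactants: 13 alkyne diol
Product: 14 (1R)-2-[(tert-butyldimethylsilyl)oxy]-1-[2-ethynyl-5-methoxy-6-methylidene-3-(propan-2-yl)cyclohex-4-en-1-yl]ethan-1-ol
Conditions: TBSCl (1.05 equiv), imidazole, CH2Cl2, 0 °C
Reagents that add atoms: tert-butyldimethylsilyl chloride, CC(C)(C)[Si](C)(C)Cl
Why: Sterically controlled silylation should take the primary hydroxyl of the 1,2-diol and leave the secondary C1–OH free.

Step 8
Reactants: 14 mono-silyl ether; 15 (2R)-2-methylbutanoic acid
Product: 16 (1R)-2-[(tert-butyldimethylsilyl)oxy]-1-[2-ethynyl-5-methoxy-6-methylidene-3-(propan-2-yl)cyclohex-4-en-1-yl]ethyl (2R)-2-methylbutanoate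
Conditions: DCC, DMAP (cat.), CH2Cl2, 0 °C → rt
Reagents that add atoms: none
Why: Steglich esterification acylates the C1 hydroxyl with retention, and the purely alkyl-substituted α-centre of the acid is not prone to epimerisation under these conditions.

Step 9
Reactants: 16 C1 ester enol ether
Product: 17 (1R)-2-[(tert-butyldimethylsilyl)oxy]-1-[2-ethynyl-6-methylidene-5-oxo-3-(propan-2-yl)cyclohexyl]ethyl (2R)-2-methylbutanoate
Conditions: (CO2H)2 (0.2 M aq.), THF, 0 °C; used crude
Reagents that add atoms: water, O
Why: Mild acid hydrolysis of the methyl enol ether, by protonation at C5 (the oxygen-stabilised site of the 2-methoxydiene), should unmask the C6 ketone without cleaving the primary silyl ether or moving the exocyclic alkene into the ring.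

Step 10
Reactants: 17 α-methylene ketone
Product: 18 (6S)-allylic alcohol: (1R)-2-[(tert-butyldimethylsilyl)oxy]-1-[2-ethynyl-5-hydroxy-6-methylidene-3-(propan-2-yl)cyclohexyl]ethyl (2R)-2-methylbutanoate (C6–OH axial, trans to the C7a side chain)
Conditions: (R)-Me-CBS oxazaborolidine (0.5 equiv), catecholborane, PhMe, −78 °C
Reagents that add atoms: none
Why: In this Corey–Bakshi–Shibata reduction the methylidene-bearing C7 acts as the large ketone substituent, so the (R)-catalyst should deliver hydride to the face that gives the (6S) axial alcohol, and at −78 °C catecholborane neither hydroborates the alkyne nor reduces the s-cis enone in the conjugate sense.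

Step 11
Reactants: 18 (6S)-allylic alcohol; 19 (2E)-3-methylpent-2-enoic acid
Product: 21 diester silyl ether (C6 (2E)-3-methylpent-2-enoate, C1 (2R)-2-methylbutanoate, C2–OTBS, C3a ethynyl), via mixed anhydride 20 (not isolated)
Conditions: 19, 2,4,6-Cl3C6H2COCl, Et3N, THF, rt; then 18, DMAP, PhMe, rt
Reagents that add atoms: none
Why: Yamaguchi esterification acylates the hindered axial allylic alcohol with retention at C6, and the mixed-anhydride route is chosen to avoid isomerising the trisubstituted enoate.

Step 12
Reactants: 21 diester silyl ether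
Product: 22 primary alcohol (C2–OH free, otherwise as 21)
Conditions: HF·pyridine, pyridine, THF, 0 °C → rt
Reagents that add atoms: none
Why: Buffered fluoride cleaves the primary silyl ether under non-basic conditions, which should suppress 1,2-acyl migration from the C1 oxygen.

Step 13
Reactants: 22 primary alcohol
Product: 23 α-acyloxy aldehyde (C2 = CHO, otherwise as 22)
Conditions: Dess–Martin periodinane, CH2Cl2, 0 °C → rt; used directly
Reagents that add atoms: none
Why: Dess–Martin oxidation takes the primary alcohol to the aldehyde without epimerising the adjacent acyloxy-bearing C1.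

Step 14
Reactants: 23 α-acyloxy aldehyde
Product: 24 (3Z)-2-hydroxy hydrindane: the target with C2 as CH–OH (either epimer at C2)
Conditions: Ni(COD)2 (15 mol %), Me2Zn (3 equiv), THF, 0 °C, slow addition of 23; aq. NH4Cl
Reagents that add atoms: dimethylzinc, C[Zn]C
Why: In this nickel-catalysed alkylative cyclisation of a 5-hexynal, oxidative cyclisation of alkyne and aldehyde on zerovalent nickel forms C2–C3, and methyl transfer from zinc followed by reductive elimination places CH3 cis to C2 (syn addition across the alkyne), which gives the Z-ethylidene; the trans-diequatorial side chains close to the trans-hydrindane and the configuration of the new carbinol is irrelevant.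

Step 15
Reactants: 24 (3Z)-2-hydroxy hydrindane
Product: 25 (1R,3Z,3aR,4R,6S,7aS)-3-ethylidene-7-methylidene-6-{[(2E)-3-methylpent-2-enoyl]oxy}-2-oxo-4-(propan-2-yl)octahydro-1H-inden-1-yl (2R)-2-methylbutanoate
Conditions: Dess–Martin periodinane, CH2Cl2, 0 °C
Reagents that add atoms: none
Why: Dess–Martin oxidation of the allylic alcohol should give the enone without touching the Z alkene, the exocyclic methylidene or the α-acyloxy stereocentre C1.

**Compound list**

1 | 3-methylbut-1-yne | CC(C)C#C | starting material
2 | (E)-(3-methylbut-1-enyl)zirconocene chloride, Cp2Zr(Cl)(CH=CH-i-Pr) | CC(C)/C=C/[Zr](Cl)(C1C=CC=C1)C1C=CC=C1 | intermediate (not isolated)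
3 | (E)-1-iodo-3-methylbut-1-ene | CC(C)/C=C/I | intermediate
4 | methoxyallene (1-methoxypropa-1,2-diene) | COC=C=C | starting material
5 | 1-lithio-1-methoxyallene | [Li]C(OC)=C=C | intermediate (not isolated)
6 | (1-methoxyallenyl)zinc chloride | Cl[Zn]C(OC)=C=C | intermediate (not isolated)
7 | (4E)-3-methoxy-6-methylhepta-1,2,4-triene | C=C=C(OC)/C=C/C(C)C | intermediate
8 | (R)-5-(hydroxymethyl)furan-2(5H)-one | O=C1C=C[C@H](CO)O1 | starting material
9 | [(2R)-5-oxo-2,5-dihydrofuran-2-yl]methyl 2,2-dimethylpropanoate | O=C1C=C[C@H](COC(=O)C(C)(C)C)O1 | intermediate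
10 | cis-fused cycloadduct lactone (H-7a, H-3a, H-4 all cis; CH2OPiv anti to C7a–C7) | C=C1C(OC)=C[C@H](C(C)C)[C@@H]2C(=O)O[C@@H](COC(=O)C(C)(C)C)[C@H]12 | intermediate
11 | lactol diol (drawn as the cis-fused five-membered lactol; anomeric mixture) | C=C1C(OC)=C[C@H](C(C)C)[C@@H]2C(O)O[C@@H](CO)[C@H]12 | intermediate
12 | trans-fused six-membered lactol (C3a epimerised; anomeric mixture) | C=C1C(OC)=C[C@H](C(C)C)[C@H]2C(O)OC[C@H](O)[C@H]12 | intermediate (not isolated)
13 | (1R)-1-[2-ethynyl-5-methoxy-6-methylidene-3-(propan-2-yl)cyclohex-4-en-1-yl]ethane-1,2-diol, ring substituents all trans | C=C1C(OC)=C[C@H](C(C)C)[C@@H](C#C)[C@@H]1[C@@H](O)CO | intermediate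
14 | primary TBS ether of 13 | C=C1C(OC)=C[C@H](C(C)C)[C@@H](C#C)[C@@H]1[C@@H](O)CO[Si](C)(C)C(C)(C)C | intermediate
15 | (2R)-2-methylbutanoic acid | CC[C@@H](C)C(=O)O | starting material
16 | C1 (2R)-2-methylbutanoate of 14 | C=C1C(OC)=C[C@H](C(C)C)[C@@H](C#C)[C@@H]1[C@@H](OC(=O)[C@H](C)CC)CO[Si](C)(C)C(C)(C)C | intermediate
17 | α-methylene ketone (C6=O) | C=C1C(=O)C[C@H](C(C)C)[C@@H](C#C)[C@@H]1[C@@H](OC(=O)[C@H](C)CC)CO[Si](C)(C)C(C)(C)C | intermediate
18 | (6S)-allylic alcohol (axial OH) | C=C1[C@@H](O)C[C@H](C(C)C)[C@@H](C#C)[C@@H]1[C@@H](OC(=O)[C@H](C)CC)CO[Si](C)(C)C(C)(C)C | intermediate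
19 | (2E)-3-methylpent-2-enoic acid | CC/C(C)=C/C(=O)O | starting material
20 | (2E)-3-methylpent-2-enoic 2,4,6-trichlorobenzoic anhydride | CC/C(C)=C/C(=O)OC(=O)c1c(Cl)cc(Cl)cc1Cl | intermediate (not isolated)
21 | diester silyl ether | C=C1[C@@H](OC(=O)/C=C(\C)CC)C[C@H](C(C)C)[C@@H](C#C)[C@@H]1[C@@H](OC(=O)[C@H](C)CC)CO[Si](C)(C)C(C)(C)C | intermediate
22 | primary alcohol | C=C1[C@@H](OC(=O)/C=C(\C)CC)C[C@H](C(C)C)[C@@H](C#C)[C@@H]1[C@@H](OC(=O)[C@H](C)CC)CO | intermediate
23 | α-acyloxy aldehyde | C=C1[C@@H](OC(=O)/C=C(\C)CC)C[C@H](C(C)C)[C@@H](C#C)[C@@H]1[C@@H](OC(=O)[C@H](C)CC)C=O | intermediate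
24 | (3Z)-2-hydroxy hydrindane (C2 epimers) | C=C1[C@@H]2[C@H](/C(=C/C)C(O)[C@@H]2OC(=O)[C@H](C)CC)[C@@H](C(C)C)C[C@@H]1OC(=O)/C=C(\C)CC | intermediate
25 | (1R,3Z,3aR,4R,6S,7aS)-3-ethylidene-7-methylidene-6-{[(2E)-3-methylpent-2-enoyl]oxy}-2-oxo-4-(propan-2-yl)octahydro-1H-inden-1-yl (2R)-2-methylbutanoate | C=C1[C@@H]2[C@H](/C(=C/C)C(=O)[C@@H]2OC(=O)[C@H](C)CC)[C@@H](C(C)C)C[C@@H]1OC(=O)/C=C(\C)CC | target

**Step count and risks**

Total steps: 15. Longest linear sequence: 14 steps (1 → 3 → 7 → 10 → … → 25).

Steps most likely to fail:

Step 4. The heat- and acid-sensitive vinylallene may dimerise or oligomerise faster than it adds to the only moderately activated butenolide, and endo selectivity may erode at the temperature needed. The fallback activates the dienophile with a removable α-halogen. It sets out from 9: bromine in CH2Cl2 at 0 °C should give the 3,4-dibromolactone F1, and Et3N then eliminates HBr to the 3-bromobutenolide F2, an α-halo dienophile of higher reactivity. Cycloaddition of F2 with 7 at lower temperature (PhMe, 60 °C) should give the bromo cycloadduct F3 with the same facial and endo preferences. Radical debromination (Bu3SnH, AIBN, PhH, 80 °C) should deliver hydrogen to the convex face and regenerate the cis-fused lactone, so the route is rejoined at 10.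

Step 6. C3a may epimerise incompletely before homologation, and the lactol may open slowly, so that epimer mixtures and base-induced degradation build up over long reaction times. The fallback separates the two events and replaces the diazophosphonate by olefination and elimination. It sets out from 11: equilibration with DBU in MeOH and isolation of the trans-fused lactol 12; Wittig reaction with Ph3P=CHCl (from (chloromethyl)triphenylphosphonium chloride and NaN(SiMe3)2, THF) should open the lactol to the chloroalkene diol F4 (E/Z mixture); excess n-BuLi (THF, −78 → 0 °C) then eliminates HCl to the alkyne, and the route is rejoined at 13.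

Step 10. Facial selectivity may be poor because reagent control has to override the intrinsic axial hydride delivery to the cyclohexanone, and conjugate reduction of the s-cis enone may compete. The fallback uses the substrate preference and then inverts. It sets out from 17: Luche reduction (NaBH4, CeCl3·7H2O, MeOH, −78 °C) should give the equatorial (6R)-allylic alcohol F5 by axial hydride attack; Mitsunobu esterification with acid 19 (PPh3, DIAD, PhMe, 0 °C) inverts C6 and installs the enoate in one operation, so the route is rejoined at 21.

**Further compounds**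

F1 | step 4 | [(2S)-3,4-dibromo-5-oxotetrahydrofuran-2-yl]methyl 2,2-dimethylpropanoate | O=C1C(Br)C(Br)[C@H](COC(=O)C(C)(C)C)O1
F2 | step 4 | [(2R)-4-bromo-5-oxo-2,5-dihydrofuran-2-yl]methyl 2,2-dimethylpropanoate (3-bromobutenolide) | O=C1C(Br)=C[C@H](COC(=O)C(C)(C)C)O1
F3 | step 4 | bromo cycloadduct (10 with Br in place of H-3a) | C=C1C(OC)=C[C@H](C(C)C)[C@]2(Br)C(=O)O[C@@H](COC(=O)C(C)(C)C)[C@H]12
F4 | step 6 | (1R)-1-[2-(2-chloroethenyl)-5-methoxy-6-methylidene-3-(propan-2-yl)cyclohex-4-en-1-yl]ethane-1,2-diol (E/Z mixture, ring substituents all trans) | C=C1C(OC)=C[C@H](C(C)C)[C@@H](C=CCl)[C@@H]1[C@@H](O)CO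
F5 | step 10 | (6R)-allylic alcohol (C6 epimer of 18, equatorial OH) | C=C1[C@H](O)C[C@H](C(C)C)[C@@H](C#C)[C@@H]1[C@@H](OC(=O)[C@H](C)CC)CO[Si](C)(C)C(C)(C)C
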